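**Retrosynthetic overview**

1. Target 18 ⇐ 17 (Zn/AcOH): reductive cleavage of the C6–O bond of a temporary spiro-γ-lactone rearomatises ring A and frees the 5-OH and the CO2H together.
2. 17 ⇐ 12 + acetaldehyde 13: a boron aldol makes C2–C3, then the aldol oxygen displaces methoxide at C8a to make O1–C8a and close ring C.
3. Enabling feature: O1–C8a=C4a–C4=O of ring C is a vinylogous ester, and C8a is one of the three oxygenated carbons of the phloroglucinol ring A. Oxidising the 5-OH phenol with capture at C6 by the side-chain carboxyl turns ring A into a 2,4-cyclohexadienone in which C8a–OMe is the β-carbon of two enones (C5=O and C4=O), while the propanoyl CH2 is the only enolisable ketone position.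
4. 12 ⇐ 11 ⇐ 9 (lactone opening, oxidative spirolactonisation); 9 ⇐ 5: a temporary δ-lactone (coumarin) fixes the side chain at C6, sets its (R) centre by asymmetric conjugate reduction and leaves a single ring C–H for iodination and Stille prenylation.
5. 5 ⇐ 2 + 3 ⇐ 1. Ring order: ring A (from flopropione) → δ-lactone (temporary) → spiro-γ-lactone with ring A dearomatised (temporary) → ring C → ring A rearomatised.

Key step: step 9

Assumption 1: the spiro carbon made in step 8 is expected as a mixture of both configurations; it is left unspecified in the SMILES of 12 and 14–17 because it returns to the planar aromatic C6 in step 10, and both epimers are carried on together.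

Assumption 2: (+)-Ipc2BOTf (made from (−)-α-pinene) is taken to send its Z-enolate to the Re face of acetaldehyde, the sense expected for chair transition states of Ipc2B Z-enolates and allyl boranes, and the (S)-ligand in step 4 is taken to give the (R)-lactone; if either sense is reversed on this substrate, the antipodal reagent or ligand is used.

**Route**

Step 1
Reactants: 1 flopropione [1-(2,4,6-trihydroxyphenyl)propan-1-one]
Product: 2 1-(2-hydroxy-4,6-dimethoxyphenyl)propan-1-one
Conditions: Me2SO4 (2.1 equiv), K2CO3, acetone, reflux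
Reagents that add atoms: dimethyl sulfate, COS(=O)(=O)OC
Why: Williamson-type O-methylation is selective for the two hydroxyls that are not hydrogen-bonded to the propanoyl carbonyl, so the chelated ortho OH (the future 5-OH) should remain free.

Step 2
Reactants: 2 1-(2-hydroxy-4,6-dimethoxyphenyl)propan-1-one; 3 oct-2-ynoic acid
Product: 4 3,5-dimethoxy-2-propanoylphenyl oct-2-ynoate
Conditions: DCC, DMAP (cat.), CH2Cl2, 0 °C to rt
Reagents that add atoms: none
Why: Steglich esterification of the only free phenol places the alkynoate next to the single open ortho carbon, the future C6.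

Step 3
Reactants: 4 3,5-dimethoxy-2-propanoylphenyl oct-2-ynoate
Product: 5 5,7-dimethoxy-4-pentyl-8-propanoyl-2H-chromen-2-one
Conditions: [(JohnPhos)Au(MeCN)]SbF6 (3 mol%), ClCH2CH2Cl, 50 °C
Reagents that add atoms: none
Why: Intramolecular alkyne hydroarylation (6-endo-dig, Friedel–Crafts type) by the cationic monovalent gold complex should close the coumarin at the only free ortho carbon, which is activated by an ortho and a para methoxy group.

Step 4
Reactants: 5 5,7-dimethoxy-4-pentyl-8-propanoyl-2H-chromen-2-one
Product: 6 (4R)-5,7-dimethoxy-4-pentyl-8-propanoyl-3,4-dihydro-2H-chromen-2-one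
Conditions: Cu(OAc)2·H2O (3 mol%), (S)-DTBM-SEGPHOS (3.3 mol%), (EtO)2MeSiH (1.3 equiv), t-BuOH (1.3 equiv), toluene, 0 °C
Reagents that add atoms: none
Why: Asymmetric conjugate reduction of the β,β-disubstituted unsaturated lactone by ligated CuH delivers hydride to one face of C4 under control of the bisphosphine and so sets the (R) side-chain centre, while the hindered, electron-rich aryl ketone should react far more slowly.

Step 5
Reactants: 6 (4R)-5,7-dimethoxy-4-pentyl-8-propanoyl-3,4-dihydro-2H-chromen-2-one
Product: 7 (4R)-6-iodo-5,7-dimethoxy-4-pentyl-8-propanoyl-3,4-dihydro-2H-chromen-2-one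
Conditions: NIS (1.1 equiv), CF3CO2H (cat.), MeCN, rt
Reagents that add atoms: N-iodosuccinimide, O=C1CCC(=O)N1I
Why: Electrophilic aromatic iodination can only take the last ring C–H, which lies between the two methoxy groups and is the most electron-rich position.

Step 6
Reactants: 7 (4R)-6-iodo-5,7-dimethoxy-4-pentyl-8-propanoyl-3,4-dihydro-2H-chromen-2-one; 8 tributyl(3-methylbut-2-en-1-yl)stannane
Product: 9 (4R)-5,7-dimethoxy-6-(3-methylbut-2-en-1-yl)-4-pentyl-8-propanoyl-3,4-dihydro-2H-chromen-2-one
Conditions: Pd(PPh3)4 (5 mol%), CuI (10 mol%), DMF, 80 °C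
Reagents that add atoms: none
Why: Stille cross-coupling of the aryl iodide with the prenylstannane should transfer the allyl unit through its tin-bearing carbon and give the linear 3-methylbut-2-enyl group without touching the lactone or ketone.

Step 7
Reactants: 9 (4R)-5,7-dimethoxy-6-(3-methylbut-2-en-1-yl)-4-pentyl-8-propanoyl-3,4-dihydro-2H-chromen-2-one
Product: 11 (3R)-3-[2-hydroxy-4,6-dimethoxy-5-(3-methylbut-2-en-1-yl)-3-propanoylphenyl]octanoic acid, via disodium salt 10 (not isolated)
Conditions: NaOH (2.5 equiv), THF/H2O, 0 °C to rt; then 1 M HCl to pH 3, 0 °C; used at once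
Reagents that add atoms: sodium hydroxide, [Na+].[OH-]
Why: Saponification opens the aryl lactone, and after cold acidification the phenol is held by a hydrogen bond to the ortho propanoyl carbonyl, exactly as the 5-OH is held in the target, which should slow relactonisation long enough for immediate use.

Step 8
Reactants: 11 (3R)-3-[2-hydroxy-4,6-dimethoxy-5-(3-methylbut-2-en-1-yl)-3-propanoylphenyl]octanoic acid
Product: 12 (4R)-8,10-dimethoxy-9-(3-methylbut-2-en-1-yl)-4-pentyl-7-propanoyl-1-oxaspiro[4.5]deca-7,9-diene-2,6-dione (both epimers at spiro C5)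
Conditions: PhI(OAc)2 (1.1 equiv), (CF3)2CHOH/CH2Cl2, −20 °C, dark
Reagents that add atoms: none
Why: Oxidative dearomatising spirolactonisation with the trivalent iodine reagent: the phenol is oxidised to a phenoxenium-type intermediate that the tethered carboxyl group captures at the ortho carbon C6 in a 5-exo closure, which protects the acid, blocks rearomatisation and leaves the propanoyl group on a 2,4-cyclohexadienone; the configuration of the new spiro carbon is of no consequence.

Step 9
Reactants: 12 (4R)-8,10-dimethoxy-9-(3-methylbut-2-en-1-yl)-4-pentyl-7-propanoyl-1-oxaspiro[4.5]deca-7,9-diene-2,6-dione; 13 acetaldehyde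
Product: 17 (2S,3R,3'R)-7-methoxy-2,3-dimethyl-8-(3-methylbut-2-en-1-yl)-3'-pentyl-2,3-dihydro-4H,5H-spiro[chromene-6,2'-oxolane]-4,5,5'-trione (both epimers at the spiro carbon), via Z-enol borinate 14 (not isolated), via boron aldolate 15 (not isolated), via syn-aldol 16 (not isolated)
Conditions: (+)-Ipc2BOTf (1.5 equiv), i-Pr2NEt (2 equiv), CH2Cl2, −78 °C; MeCHO (5 equiv), −78 to −20 °C; then MeOH, CF3CO2H, 0 °C
Reagents that add atoms: none
Why: Soft enolisation of the propanoyl ketone by (+)-Ipc2BOTf/i-Pr2NEt gives the Z-enol borinate 14, which adds to acetaldehyde through a closed chair (Zimmerman–Traxler) transition state to form C2–C3; methanolysis frees syn-aldol 16, whose hydroxyl adds to C8a of the β-methoxy enone and expels methanol under acid, forming O1–C8a. The closest known reaction type is the Paterson boron aldol of β-alkoxy- or β-chlorovinyl ethyl ketones followed by acid cyclisation to cis-2,3-disubstituted 2,3-dihydro-4H-pyran-4-ones, the stepwise counterpart of the Danishefsky diene–aldehyde cyclocondensation. Ring C closes by a 6-endo-trig oxa-Michael addition followed by β-elimination of methoxide. The C2/C3 relative configuration (syn aldol, hence cis-2,3-dimethyl) follows from the Z-enolate geometry in the chair with the aldehyde methyl equatorial, and the absolute configuration (2S,3R) from the isopinocampheyl ligands, which direct the enolate to the Re face of acetaldehyde. The step needs chemoselective enolisation (the propanoyl CH2 is the only ketone α-C–H and the γ-lactone is not enolised by a boron triflate/amine pair), site-selective closure (only C8a, not C7, lies within reach of the aldol oxygen in a six-membered ring) and retention of the cis relationship, which the acid-mediated, base-free closure secures.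

Step 10
Reactants: 17 (2S,3R,3'R)-7-methoxy-2,3-dimethyl-8-(3-methylbut-2-en-1-yl)-3'-pentyl-2,3-dihydro-4H,5H-spiro[chromene-6,2'-oxolane]-4,5,5'-trione
Product: 18 (3R)-3-[(2S,3R)-5-hydroxy-7-methoxy-2,3-dimethyl-8-(3-methylbut-2-en-1-yl)-4-oxo-3,4-dihydro-2H-chromen-6-yl]octanoic acid (CNP0217102.1)
Conditions: Zn dust, AcOH/THF, 0 °C to rt
Reagents that add atoms: none
Why: Reductive cleavage of an α-acyloxy ketone by Zn/AcOH, driven here by rearomatisation, expels the lactone carboxylate from C6 and so releases the 5-OH phenol and the free acid together under mildly acidic conditions that should leave the cis-2,3-dimethyl unit unepimerised.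

**Compound list**

1 | flopropione, 1-(2,4,6-trihydroxyphenyl)propan-1-one | CCC(=O)c1c(O)cc(O)cc1O | starting material
2 | 1-(2-hydroxy-4,6-dimethoxyphenyl)propan-1-one | CCC(=O)c1c(O)cc(OC)cc1OC | intermediate
3 | oct-2-ynoic acid | CCCCCC#CC(=O)O | starting material
4 | 3,5-dimethoxy-2-propanoylphenyl oct-2-ynoate | CCCCCC#CC(=O)Oc1cc(OC)cc(OC)c1C(=O)CC | intermediate
5 | 5,7-dimethoxy-4-pentyl-8-propanoyl-2H-chromen-2-one | CCCCCC1=CC(=O)Oc2c1c(OC)cc(OC)c2C(=O)CC | intermediate
6 | (4R)-5,7-dimethoxy-4-pentyl-8-propanoyl-3,4-dihydro-2H-chromen-2-one | CCCCC[C@@H]1CC(=O)Oc2c1c(OC)cc(OC)c2C(=O)CC | intermediate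
7 | (4R)-6-iodo-5,7-dimethoxy-4-pentyl-8-propanoyl-3,4-dihydro-2H-chromen-2-one | CCCCC[C@@H]1CC(=O)Oc2c1c(OC)c(I)c(OC)c2C(=O)CC | intermediate
8 | tributyl(3-methylbut-2-en-1-yl)stannane | CCCC[Sn](CCCC)(CCCC)CC=C(C)C | starting material
9 | (4R)-5,7-dimethoxy-6-(3-methylbut-2-en-1-yl)-4-pentyl-8-propanoyl-3,4-dihydro-2H-chromen-2-one | CCCCC[C@@H]1CC(=O)Oc2c1c(OC)c(CC=C(C)C)c(OC)c2C(=O)CC | intermediate
10 | disodium salt of 11 (phenolate carboxylate, 3R) | CCCCC[C@H](CC(=O)[O-])c1c([O-])c(C(=O)CC)c(OC)c(CC=C(C)C)c1OC.[Na+].[Na+] | intermediate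
11 | (3R)-3-[2-hydroxy-4,6-dimethoxy-5-(3-methylbut-2-en-1-yl)-3-propanoylphenyl]octanoic acid | CCCCC[C@H](CC(=O)O)c1c(O)c(C(=O)CC)c(OC)c(CC=C(C)C)c1OC | intermediate
12 | (4R)-8,10-dimethoxy-9-(3-methylbut-2-en-1-yl)-4-pentyl-7-propanoyl-1-oxaspiro[4.5]deca-7,9-diene-2,6-dione, both epimers at spiro C5 | CCCCC[C@@H]1CC(=O)OC12C(=O)C(C(=O)CC)=C(OC)C(CC=C(C)C)=C2OC | intermediate
13 | acetaldehyde | CC=O | starting material
14 | (Z)-enol diisopinocampheylborinate of 12 (Ipc groups from (−)-α-pinene) | C/C=C(\OB([C@H]3C[C@H]4C[C@H](C4(C)C)[C@@H]3C)[C@H]3C[C@H]4C[C@H](C4(C)C)[C@@H]3C)C1=C(OC)C(CC=C(C)C)=C(OC)C2(OC(=O)C[C@H]2CCCCC)C1=O | intermediate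
15 | diisopinocampheylboron aldolate of 16 | C[C@H](OB([C@H]3C[C@H]4C[C@H](C4(C)C)[C@@H]3C)[C@H]3C[C@H]4C[C@H](C4(C)C)[C@@H]3C)[C@@H](C)C(=O)C1=C(OC)C(CC=C(C)C)=C(OC)C2(OC(=O)C[C@H]2CCCCC)C1=O | intermediate
16 | (4R)-7-[(2R,3S)-3-hydroxy-2-methylbutanoyl]-8,10-dimethoxy-9-(3-methylbut-2-en-1-yl)-4-pentyl-1-oxaspiro[4.5]deca-7,9-diene-2,6-dione (syn-aldol) | C[C@H](O)[C@@H](C)C(=O)C1=C(OC)C(CC=C(C)C)=C(OC)C2(OC(=O)C[C@H]2CCCCC)C1=O | intermediate
17 | (2S,3R,3'R)-7-methoxy-2,3-dimethyl-8-(3-methylbut-2-en-1-yl)-3'-pentyl-2,3-dihydro-4H,5H-spiro[chromene-6,2'-oxolane]-4,5,5'-trione, both epimers at the spiro carbon | C[C@@H]1OC2=C(C(=O)[C@@H]1C)C(=O)C3(OC(=O)C[C@H]3CCCCC)C(OC)=C2CC=C(C)C | intermediate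
18 | (3R)-3-[(2S,3R)-5-hydroxy-7-methoxy-2,3-dimethyl-8-(3-methylbut-2-en-1-yl)-4-oxo-3,4-dihydro-2H-chromen-6-yl]octanoic acid | CCCCC[C@H](CC(=O)O)c1c(O)c2c(c(CC=C(C)C)c1OC)O[C@@H](C)[C@@H](C)C2=O | target

**Step count and risks**

Total steps: 10. Longest linear sequence: 10 steps (1 → 18); compounds 3, 8 and 13 are bought.

Steps most likely to fail:

1. Step 9. What may go wrong: sluggish or unselective enolisation of the crowded ketone by the bulky borane, internal coordination of boron by the C5 carbonyl that erodes facial control, or partial epimerisation at C3 during ring closure. Fallback (sets out from 12, returns at 17): the ketone is first converted with Me3SiOTf/Et3N into the (Z)-trimethylsilyl dienol ether F1. A Mukaiyama aldol addition to 13 under a chiral acyloxyborane Lewis acid (made from a tartaric acid monoester and BH3·THF) follows; here the catalyst binds the small aldehyde and the hindered nucleophile reacts through an open, syn-selective transition state, which should give the silylated syn-aldol F2. The two possible syn adducts are diastereomers because of the side-chain centre and can be separated if facial control is incomplete. CF3CO2H in MeOH/CH2Cl2 then removes the silyl group and closes ring C to 17.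

2. Step 8. What may go wrong: capture of the oxidised phenol at the prenyl-bearing para carbon C8 by solvent or acetate, or loss of the benzylic hydrogen to an ortho-quinone methide, in place of 5-exo closure by the carboxyl group. Fallback (sets out from 11, returns at 18): the para pathway is used on purpose. The acid is protected as the tert-butyl ester F3 (N,N-dimethylformamide di-tert-butyl acetal, toluene, 80 °C). PhI(OAc)2 in MeOH should give the para-quinol methyl ether F4, a 2,5-cyclohexadienone in which C8a–OMe is again a β-methoxy enone carbon. The boron aldol and ring closure of step 9 then give the pyranone F5, Zn/AcOH expels the C8 methoxy group and rearomatises ring A to the tert-butyl ester F6, and CF3CO2H/CH2Cl2 at 0 °C releases 18.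

3. Step 4. What may go wrong: incomplete facial control at the hindered, trisubstituted lactone double bond, or competing 1,2-reduction of the ketone or lactone carbonyl by the ligated CuH. Fallback (sets out from 2, returns at 6): the centre is made by C–C instead of C–H bond formation. Phenol 2 is esterified with propiolic acid (DCC, DMAP) to the aryl propiolate F7, and [(JohnPhos)Au(MeCN)]SbF6 closes it to the 4-unsubstituted coumarin F8. A conjugate addition of n-C5H11MgBr catalysed by CuBr·SMe2 and a chiral ferrocenyl diphosphine (t-BuOMe, −78 °C) then installs the pentyl group enantioselectively to give 6.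

Further compounds
F1 | step 9 | (Z)-trimethylsilyl dienol ether of 12 | C/C=C(\O[Si](C)(C)C)C1=C(OC)C(CC=C(C)C)=C(OC)C2(OC(=O)C[C@H]2CCCCC)C1=O
F2 | step 9 | trimethylsilyl ether of syn-aldol 16 | C[C@H](O[Si](C)(C)C)[C@@H](C)C(=O)C1=C(OC)C(CC=C(C)C)=C(OC)C2(OC(=O)C[C@H]2CCCCC)C1=O
F3 | step 8 | tert-butyl (3R)-3-[2-hydroxy-4,6-dimethoxy-5-(3-methylbut-2-en-1-yl)-3-propanoylphenyl]octanoate | CCCCC[C@H](CC(=O)OC(C)(C)C)c1c(O)c(C(=O)CC)c(OC)c(CC=C(C)C)c1OC
F4 | step 8 | tert-butyl (3R)-3-[2,4,5-trimethoxy-4-(3-methylbut-2-en-1-yl)-6-oxo-5-propanoylcyclohexa-1,5-dien-1-yl... para-quinol methyl ether of F3, both epimers at C8 | CCCCC[C@H](CC(=O)OC(C)(C)C)C1=C(OC)C(OC)(CC=C(C)C)C(OC)=C(C(=O)CC)C1=O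
F5 | step 8 | tert-butyl (3R)-3-[(2S,3R)-7,8-dimethoxy-2,3-dimethyl-8-(3-methylbut-2-en-1-yl)-4,5-dioxo-2,3,5,8-tetrahydro-4H-chromen-6-yl]octanoate, both epimers at C8 | C[C@@H]1OC2=C(C(=O)[C@@H]1C)C(=O)C([C@H](CCCCC)CC(=O)OC(C)(C)C)=C(OC)C2(OC)CC=C(C)C
F6 | step 8 | tert-butyl ester of 18 | CCCCC[C@H](CC(=O)OC(C)(C)C)c1c(O)c2c(c(CC=C(C)C)c1OC)O[C@@H](C)[C@@H](C)C2=O
F7 | step 4 | 3,5-dimethoxy-2-propanoylphenyl prop-2-ynoate | C#CC(=O)Oc1cc(OC)cc(OC)c1C(=O)CC
F8 | step 4 | 5,7-dimethoxy-8-propanoyl-2H-chromen-2-one | CCC(=O)c1c(OC)cc(OC)c2C=CC(=O)Oc12
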